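(The rate constants are made up; the result is computed.)

We decided to count turnovers for each step before either of us took a side.

    Q + D ⇌ E + Z (K1 = 1.33, k1 = 0.00133 M⁻¹ s⁻¹)
    2 Q → Q2 (k2 = 6.06 × 10⁻⁷ M⁻¹ s⁻¹)

| flask | Q | D | time |
|---|---|---|---|
| midnight | 0.53 M | 1.02 equiv | 40 h |
| autumn | 1.5 M | 1.02 equiv | 40 h |

- percent here means Q units held: one Q2 counts as two
- two of one species on the left: rate k times its square, two consumed each time
- each molecule carries two end groups: a chain counts once for every two ends that are left, dead ends included; the units are half of the end groups of the two monomers charged
- a link that another step uses up counts as cut, two dead ends; so do two ends of one kind that react with each other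
- run time (midnight): 40 h

* which of the two ends with the longer chains by the average number of monomer units in a chain (unreacted monomers counted as chains of one) ("neither" if they lie within 10%) (midnight / autumn / neither)
* average number of monomer units in a chain (unreacted monomers counted as chains of one) at the end, midnight
* average number of monomer units in a chain (unreacted monomers counted as chains of one) at the end, autumn

The first of us holds the balance view. The forward half-life of Q in midnight is 0.27 h, and the run is far longer than that: 149 half-lives, so the link step should reach its balance. In the closed flask c(Z) equals c(E) as far as the link step goes, so 1.33 is the square of the linked share over the product of the unlinked shares of Q and D, all counted as shares of the Q charged. The concentrations cancel. With 1.02 equiv of D, the linked share of Q (the equilibrium conversion) is 54.1% in midnight and autumn alike, which leaves 45.9% of Q free and gives chains of 2.15.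

The second of us holds the side-step view. Reckoned at the charge, Q turns over 0.0925 times in midnight and 0.262 times in autumn by the Q-with-Q step. Taking those counts as shares of Q lost, and each lost unit as one link lost, gives chains of 1.80 and 1.38, a gap of 30.4%, more than the margin, so autumn is shorter.

My reckoning corrects this count. The rate goes with the square of free Q, and Q stands at its free share, so the loss is the spoiled share, the turnovers at the charge times the square of the free share: 1.95% in midnight and 5.52% in autumn. Charging one link per spoiled unit, a harsh price, gives 2.07 and 1.93, a gap of 7.25%, less than the margin. I commit to neither, with midnight between 2.07 and 2.15 and autumn between 1.93 and 2.15.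

The forecast takes the balance side, with neither, 2.13 for midnight and 2.09 for autumn, both shorter than the plain balance figure of 2.15. Its ground: “The slow Q + Q side reaction removes only a few percent of the links”.

The flasks give neither: chains of 2.13 in midnight and 2.09 in autumn, with Q2 at 1.92% and 5.10% of the Q charged. The side-step view has its region later: at 400 h the chains stand at 1.97 in midnight and 1.78 in autumn, so autumn is shorter, by 10.4% of its own length, close to the margin. The neighbouring midnight flask with 4.10 equiv of D takes the same reckoning: linked share 83.8%, free share 16.2%, spoiled share 0.243%. That flask ends with Q at 16.1%, Q2 at 0.253% and chains of 1.49.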